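Ring C, the pyranone, is cut at three bonds: C4a–C4, C4–C3 and O1–C2. The cut works because C4 is a lone carbonyl carbon lodged between A-ring carbon C4a and the C3=C2 pair that bears ring B. C4 therefore maps onto carbon monoxide and C2–C3 onto an arylacetylene. One palladium-catalysed operation joins iodophenol, CO and alkyne and closes ring C. The precursor is a fully oxygenated o-iodophenol with iodine at the future C4a, the only free OH at C8a, and methoxy groups at C5, C7 and C8. This locks the 5,7,8 pattern before cyclisation. Peri-selective loss of the 5-O-methyl group completes the synthesis.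

Key step: step 7

Remark: the target has no stereocentre, stereogenic axis or configurable double bond, so it is achiral and the drawn structure is the only form to be made.
Atom map: C1–C6 of aldehyde 1 become C8, C8a, C4a, C5, C6 and C7 of the flavone.

Step 1
Reactants: 1 2-hydroxy-4,6-dimethoxybenzaldehyde
Product: 2 2,4-dimethoxy-6-(methoxymethoxy)benzaldehyde
Conditions: MOMCl, i-Pr2NEt, CH2Cl2, 0 °C → rt
Reagents that add atoms: chloromethyl methyl ether (MOMCl), COCCl
Why: Base-mediated O-alkylation of the phenol by the very electrophilic α-chloro ether overcomes the hydrogen bond to the aldehyde, and MOM is chosen because it survives peracid, carbonate and butyllithium, steers the later lithiation and leaves under mild acid.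

Step 2
Reactants: 2 2,4-dimethoxy-6-(methoxymethoxy)benzaldehyde
Product: 4 2,4-dimethoxy-6-(methoxymethoxy)phenol, via aryl formate 3 (not isolated)
Conditions: mCPBA, CH2Cl2, 0 °C → rt; aq. NaHCO3 wash, concentrate; then K2CO3 (cat.), MeOH, Ar, rt
Reagents that add atoms: m-chloroperoxybenzoic acid (mCPBA), O=C(OO)c1cccc(Cl)c1
Why: Baeyer–Villiger oxidation with aryl migration is strongly favoured on a 2,4,6-trioxygenated ring (this peracid form of the Dakin reaction is needed because the alkaline hydrogen peroxide version relies on a free ortho or para hydroxyl, which is masked here), and carbonate-catalysed transesterification of 3 frees the phenol without touching the MOM acetal.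

Step 3
Reactants: 4 2,4-dimethoxy-6-(methoxymethoxy)phenol
Product: 5 1,2,5-trimethoxy-3-(methoxymethoxy)benzene
Conditions: MeI, K2CO3, DMF, rt
Reagents that add atoms: iodomethane, CI
Why: Williamson O-methylation of the only free phenol is unambiguous and promptly removes the oxidation-prone trialkoxyphenol from the sequence.

Step 4
Reactants: 5 1,2,5-trimethoxy-3-(methoxymethoxy)benzene
Product: 7 2-iodo-1,4,5-trimethoxy-3-(methoxymethoxy)benzene, via aryllithium 6 (not isolated)
Conditions: n-BuLi, Et2O, 0 °C → rt (no TMEDA); then I2, THF, −78 °C → rt
Reagents that add atoms: iodine, II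
Why: In this directed ortho-metalation butyllithium is pre-complexed by the bidentate OMOM group, a stronger director than OMe, so in a weakly coordinating medium it should remove H4 (between OMOM and 5-OMe) rather than H6 (between two OMe groups), and iodine then traps 6 at that carbon.

Step 5
Reactants: 7 2-iodo-1,4,5-trimethoxy-3-(methoxymethoxy)benzene
Product: 8 2-iodo-3,5,6-trimethoxyphenol
Conditions: p-TsOH·H2O (cat.), MeOH, 40 °C, dark
Reagents that add atoms: none
Why: Acid-catalysed transacetalisation to methanol cleaves the aryl MOM ether, and a catalytic sulfonic acid at mild temperature is chosen to avoid protodeiodination of the electron-rich ring while the aryl methyl ethers stay inert.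

Step 6
Reactants: 9 2,3-dimethoxybenzaldehyde
Product: 10 1-ethynyl-2,3-dimethoxybenzene
Conditions: dimethyl (1-diazo-2-oxopropyl)phosphonate, K2CO3, MeOH, rt
Reagents that add atoms: dimethyl (1-diazo-2-oxopropyl)phosphonate, COP(=O)(OC)C(=[N+]=[N-])C(C)=O
Why: In the Ohira–Bestmann (Seyferth–Gilbert) homologation, methanolysis of the reagent gives the diazomethylphosphonate anion, which olefinates the non-enolisable aldehyde, and loss of nitrogen with a 1,2-hydride shift delivers the terminal alkyne under conditions harmless to aryl ethers.

Step 7
Reactants: 8 2-iodo-3,5,6-trimethoxyphenol; 10 1-ethynyl-2,3-dimethoxybenzene; 11 carbon monoxide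
Product: 14 2-(2,3-dimethoxyphenyl)-5,7,8-trimethoxychromen-4-one, via hydroxyaryl ynone 12 (not isolated), via diethylamino enone 13 (not isolated)
Conditions: PdCl2(dppf) (5 mol %), CO (20 bar), Et2NH (solvent and base), 120 °C, autoclave, copper-free, degassed
Reagents that add atoms: none
Why: Pd(0) inserts into the C–I bond of 8, CO inserts to give an aroyl–Pd(II) species, and the acetylide formed from 10 and Et2NH is passed to palladium and reductively eliminated, which makes C4a–C4 and C4–C3 and gives ynone 12 (carbonylative Sonogashira coupling). Et2NH then adds in conjugate fashion to 12 to give β-amino enone 13, whose β-carbon (future C2) is attacked by the C8a hydroxyl and expels Et2NH, forming O1–C2. The pyranone thus closes by a 6-endo-trig oxa-Michael addition–elimination, equal overall to a 6-endo-dig closure of 12, and this one-pot flavone synthesis from o-iodophenols, CO and terminal arylacetylenes is established chemistry. Flavone rather than aurone is secured by the amine relay, which fixes the electrophilic site at the β-carbon and leaves no path for 5-exo attack at the α-carbon. Carbonylative rather than direct coupling (which would end in a 2-arylbenzofuran) is secured by CO pressure and the absence of copper, and the two ortho substituents shield the aroyl carbon from diethylamine so that amide formation should stay minor. No stereocentre is created, and because O5 is capped as its methyl ether only the C8a oxygen can cyclise, so the 5,7,8 pattern cannot scramble.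

Step 8
Reactants: 14 2-(2,3-dimethoxyphenyl)-5,7,8-trimethoxychromen-4-one
Product: 16 5-hydroxy-2',3',7,8-tetramethoxyflavone, via dichloroboron chelate 15 (not isolated)
Conditions: BCl3 (1 M in CH2Cl2, 1.5 equiv), CH2Cl2, −78 → 0 °C; then H2O
Reagents that add atoms: none
Why: In this chelation-controlled Lewis-acid ether cleavage boron binds the C4 carbonyl and the peri 5-OMe oxygen in a six-membered chelate and chloride removes that methyl group alone, while a small excess of BCl3 at low temperature spares the 7-, 8-, 2'- and 3'-methoxy groups and avoids the hot protic acid that would invite Wessely–Moser isomerisation.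

Compound list
1 | 2-hydroxy-4,6-dimethoxybenzaldehyde | COc1cc(O)c(C=O)c(OC)c1 | starting material
2 | 2,4-dimethoxy-6-(methoxymethoxy)benzaldehyde | COCOc1cc(OC)cc(OC)c1C=O | intermediate
3 | 2,4-dimethoxy-6-(methoxymethoxy)phenyl formate (aryl formate, formed in the flask) | COCOc1cc(OC)cc(OC)c1OC=O | intermediate
4 | 2,4-dimethoxy-6-(methoxymethoxy)phenol | COCOc1cc(OC)cc(OC)c1O | intermediate
5 | 1,2,5-trimethoxy-3-(methoxymethoxy)benzene | COCOc1cc(OC)cc(OC)c1OC | intermediate
6 | 3,4,6-trimethoxy-2-(methoxymethoxy)phenyllithium (aryllithium, formed in the flask) | [Li]c1c(OCOC)c(OC)c(OC)cc1OC | intermediate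
7 | 2-iodo-1,4,5-trimethoxy-3-(methoxymethoxy)benzene | COCOc1c(I)c(OC)cc(OC)c1OC | intermediate
8 | 2-iodo-3,5,6-trimethoxyphenol | COc1cc(OC)c(OC)c(O)c1I | intermediate
9 | 2,3-dimethoxybenzaldehyde | COc1cccc(C=O)c1OC | starting material
10 | 1-ethynyl-2,3-dimethoxybenzene | C#Cc1cccc(OC)c1OC | intermediate
11 | carbon monoxide | [C-]#[O+] | starting material
12 | 3-(2,3-dimethoxyphenyl)-1-(2-hydroxy-3,4,6-trimethoxyphenyl)prop-2-yn-1-one (hydroxyaryl ynone, formed in the flask) | COc1cccc(C#CC(=O)c2c(O)c(OC)c(OC)cc2OC)c1OC | intermediate
13 | (E)-3-(diethylamino)-3-(2,3-dimethoxyphenyl)-1-(2-hydroxy-3,4,6-trimethoxyphenyl)prop-2-en-1-one (diethylamino enone, formed in the flask; drawn E, the push–pull C=C rotates easily and its geometry is lost on closure) | CCN(CC)/C(=C/C(=O)c1c(O)c(OC)c(OC)cc1OC)c1cccc(OC)c1OC | intermediate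
14 | 2-(2,3-dimethoxyphenyl)-5,7,8-trimethoxychromen-4-one | COc1cccc(-c2cc(=O)c3c(OC)cc(OC)c(OC)c3o2)c1OC | intermediate
15 | 5-(dichloroboryloxy)-2-(2,3-dimethoxyphenyl)-7,8-dimethoxychromen-4-one (boron also bound to the C4 carbonyl oxygen, formed in the flask) | COc1cccc(-c2cc(=O)c3c(OB(Cl)Cl)cc(OC)c(OC)c3o2)c1OC | intermediate
16 | 5-hydroxy-2',3',7,8-tetramethoxyflavone, achiral | COc1cccc(-c2cc(=O)c3c(O)cc(OC)c(OC)c3o2)c1OC | target

Total step count: 8. Longest linear sequence: 7 (steps 1–5, 7, 8). Step 6 is a one-step branch.

Steps most likely to fail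

**Step 7.** Oxidative addition into the electron-rich C–I bond flanked by OH and OMe may be slow. Reduction of the C–I bond, capture of the aroyl–palladium species by diethylamine, or CO-free coupling followed by benzofuran closure could then take over.

The fallback makes the same three bonds stepwise, without palladium or CO gas, and brings in C4 as a carbamoyl chloride. It sets out from 10 and 7 and returns at 14. Alkyne 10 is deprotonated (n-BuLi, THF, −78 °C) and acylated with N-methoxy-N-methylcarbamoyl chloride. This gives the Weinreb amide 3-(2,3-dimethoxyphenyl)-N-methoxy-N-methylprop-2-ynamide F1. Iodine–lithium exchange on 7 (n-BuLi, THF, −78 °C) regenerates aryllithium 6, which should add once to F1. The product is the MOM-protected ynone 3-(2,3-dimethoxyphenyl)-1-[3,4,6-trimethoxy-2-(methoxymethoxy)phenyl]prop-2-yn-1-one F2. Catalytic p-TsOH in MeOH frees the phenol to give 12, this time isolated. Et2NH in EtOH at 60 °C then carries 12 through 13 to 14.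

**Step 4.** Deprotonation may be shared between C4 and C6, since both carbons lie between two oxygen substituents. Part of the iodine would then end up on a carbon that is useless for ring closure.

The fallback uses electrophilic rather than anionic site control and places iodine first. It sets out from 1 and returns at 7. Aldehyde 1 is iodinated (NIS, MeCN, 0 °C → rt). In 2-hydroxy-4,6-dialkoxyaryl carbonyl compounds the hydrogen-bonded hydroxyl sends halogen to its own ortho carbon, so this should give 2-hydroxy-3-iodo-4,6-dimethoxybenzaldehyde F3. The site can be checked, and any isomer removed, at this first stage. MOMCl/i-Pr2NEt gives 3-iodo-4,6-dimethoxy-2-(methoxymethoxy)benzaldehyde F4. mCPBA gives 3-iodo-4,6-dimethoxy-2-(methoxymethoxy)phenyl formate F5. K2CO3/MeOH gives 3-iodo-4,6-dimethoxy-2-(methoxymethoxy)phenol F6, and MeI/K2CO3 gives 7.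

**Step 8.** Once the chelate has formed, surplus Lewis acid may strip a second methyl group from the crowded 8-OMe or 2'-OMe.

The fallback turns the selectivity problem round. It sets out from 14 and returns at 16. Exhaustive demethylation (BBr3, CH2Cl2, −78 °C → rt, argon) gives 2-(2,3-dihydroxyphenyl)-5,7,8-trihydroxychromen-4-one F7, which is handled without exposure to air. Partial methylation (Me2SO4, 4 equiv, K2CO3, acetone, reflux, argon) should then cap the four ordinary phenols. The chelated and least nucleophilic 5-OH stays free, which gives 16.

Further compounds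
F1 | step 7 | 3-(2,3-dimethoxyphenyl)-N-methoxy-N-methylprop-2-ynamide | CON(C)C(=O)C#Cc1cccc(OC)c1OC
F2 | step 7 | 3-(2,3-dimethoxyphenyl)-1-[3,4,6-trimethoxy-2-(methoxymethoxy)phenyl]prop-2-yn-1-one | COCOc1c(C(=O)C#Cc2cccc(OC)c2OC)c(OC)cc(OC)c1OC
F3 | step 4 | 2-hydroxy-3-iodo-4,6-dimethoxybenzaldehyde | COc1cc(OC)c(I)c(O)c1C=O
F4 | step 4 | 3-iodo-4,6-dimethoxy-2-(methoxymethoxy)benzaldehyde | COCOc1c(I)c(OC)cc(OC)c1C=O
F5 | step 4 | 3-iodo-4,6-dimethoxy-2-(methoxymethoxy)phenyl formate | COCOc1c(I)c(OC)cc(OC)c1OC=O
F6 | step 4 | 3-iodo-4,6-dimethoxy-2-(methoxymethoxy)phenol | COCOc1c(I)c(OC)cc(OC)c1O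
F7 | step 8 | 2-(2,3-dihydroxyphenyl)-5,7,8-trihydroxychromen-4-one | Oc1cccc(-c2cc(=O)c3c(O)cc(O)c(O)c3o2)c1O
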